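**Retrosynthetic overview**

1. Numbering used throughout (abietane type): ring A = cyclohexane C1–C5/C10 (gem-dimethyl on C4); ring B = cyclopentane C5/C7/C8/C9/C10 (CHO on C7); ring C = enol-dione C8/C9/C11–C14; ring D = cyclohexene fused on C8–C9.
2. Target ⇒ hydrolysis of a C12 methyl enol ether ⇒ ring D by Diels–Alder addition of myrcene across C8=C9 of a 12-methoxy-11,14-quinone ⇒ quinone from a trimethoxyarene, CHO from a vinyl group.
3. Key disconnection: C5–C10 and C7–C8 together, a cationic formal [3+2] bicyclization that closes rings A and B at once from an acyclic aryl dienyl carbinol.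
4. Enabling feature: ring B is an indane-type ring whose quaternary benzylic carbon C10 and CHO-bearing C7 sit on adjacent carbons C9 and C8 of ring C. Ring C can be carried as an electron-rich arene with C8–H para to an OMe group, so C10(+)–C9=C8 acts as a three-carbon unit toward the C5=C7 alkene tethered through C1–C4.
5. Ring order: C (bought as arene) → A + B (step 7) → D (step 10); the carbinol comes from an aryllithium and a dienyl methyl ketone.

Key step: step 7

Remark: the target is treated as the 12-hydroxy-11,14-dione tautomer written in its SMILES string, and the antipode of the chiral acid needed in step 7 is taken to be fixed in a first screen.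

**Route**

Step 1
Reactants: 1 1,2,4-trimethoxybenzene
Product: 3 2-(2,3,6-trimethoxyphenyl)propan-2-ol, via (2,3,6-trimethoxyphenyl)lithium 2 (not isolated)
Conditions: n-BuLi (1.1 equiv), THF, 0 °C, 1 h; acetone, −78 °C → rt; H2O
Reagents that add atoms: acetone, CC(C)=O
Why: Directed ortho-metalation removes the proton flanked by two methoxy groups and the aryllithium undergoes 1,2-addition to acetone; no stereocentre is formed.

Step 2
Reactants: 3 2-(2,3,6-trimethoxyphenyl)propan-2-ol
Product: 4 1,2,4-trimethoxy-3-(propan-2-yl)benzene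
Conditions: Et3SiH (2 equiv), CF3CO2H (5 equiv), CH2Cl2, 0 °C → rt
Reagents that add atoms: none
Why: Ionic hydrogenation of a tertiary benzylic alcohol, which should proceed through the doubly ortho-methoxy-stabilised benzylic cation trapped by hydride from the silane.

Step 3
Reactants: 5 2-methylpropanenitrile; 6 2-(3-chloropropyl)-2-methyl-1,3-dioxolane
Product: 8 2,2-dimethyl-5-(2-methyl-1,3-dioxolan-2-yl)pentanenitrile, via 2-lithio-2-methylpropanenitrile 7 (not isolated)
Conditions: LiN(i-Pr)2 (1.1 equiv), THF, −78 °C; then 6, DMPU, −78 → 25 °C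
Reagents that add atoms: none
Why: SN2 C-alkylation of the lithiated nitrile with a primary chloride should build the gem-dimethyl quaternary carbon C4 while the ketone stays masked as its dioxolane.

Step 4
Reactants: 8 2,2-dimethyl-5-(2-methyl-1,3-dioxolan-2-yl)pentanenitrile
Product: 10 2,2-dimethyl-5-(2-methyl-1,3-dioxolan-2-yl)pentanal, via N-aluminated aldimine 9 (not isolated)
Conditions: i-Bu2AlH (1.2 equiv), CH2Cl2, −78 °C; aq. potassium sodium tartrate (KNaC4H4O6), 0 °C → rt
Reagents that add atoms: water, O
Why: Partial reduction of a nitrile to the aldimine–alane and its hydrolysis to the aldehyde; the alpha-quaternary centre excludes enolisation and over-reduction, and the dioxolane should survive the near-neutral work-up.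

Step 5
Reactants: 10 2,2-dimethyl-5-(2-methyl-1,3-dioxolan-2-yl)pentanal
Product: 12 (7E)-6,6-dimethyldeca-7,9-dien-2-one, via dienyl dioxolane 11 (not isolated)
Conditions: diethyl allylphosphonate (1.3 equiv), n-BuLi (1.25 equiv), THF/HMPA, −78 °C → rt; then 1 M aq. HCl, THF, rt, 2 h
Reagents that add atoms: diethyl prop-2-en-1-ylphosphonate, C=CCP(=O)(OCC)OCC; water, O
Why: Horner–Wadsworth–Emmons olefination with the lithiated allylphosphonate should give the terminal (E)-1,3-diene (alpha-attack in the presence of HMPA, E-selective elimination), and the acidic work-up hydrolyses the dioxolane to the methyl ketone.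

Step 6
Reactants: 4 1,2,4-trimethoxy-3-(propan-2-yl)benzene; 12 (7E)-6,6-dimethyldeca-7,9-dien-2-one
Product: 15 (7E)-6,6-dimethyl-2-[2,3,5-trimethoxy-4-(propan-2-yl)phenyl]deca-7,9-dien-2-ol (racemic), via aryllithium 13 (not isolated), via arylcerium dichloride 14 (not isolated)
Conditions: 4, n-BuLi (1.1 equiv), TMEDA, THF, 0 °C; CeCl3 (anhydrous, 1.2 equiv), −78 °C; 12, −78 → 0 °C; H2O
Reagents that add atoms: none
Why: Directed ortho-metalation followed by organocerium 1,2-addition to the enolisable methyl ketone; lithiation should occur at the ring proton next to the 1-OMe group (two meta-OMe groups acidify it, whereas the other ring proton is para to OMe and shielded by the 4-OMe methyl pushed toward it by the isopropyl group), and the carbinol stereocentre, formed racemic, is erased in step 7.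

Step 7
Reactants: 15 (7E)-6,6-dimethyl-2-[2,3,5-trimethoxy-4-(propan-2-yl)phenyl]deca-7,9-dien-2-ol
Product: 18 (4bS,8aS,9R)-9-ethenyl-1,3,4-trimethoxy-4b,8,8-trimethyl-2-(propan-2-yl)-4b,5,6,7,8,8a-hexahydro-9H-fluorene, via tertiary benzylic cation 16 (not isolated), via ring-A allyl cation 17 (not isolated)
Conditions: chiral confined imidodiphosphorimidate Brønsted acid (IDPi, 5 mol %; antipode chosen in a screen), 5 Å molecular sieves, toluene, −40 °C
Reagents that add atoms: none
Why: Proposed new method: the strong confined chiral Brønsted acid ionises the tertiary benzylic carbinol to the planar C10 cation 16, held in toluene as a contact ion pair with the chiral imidodiphosphorimidate anion, and this anion is asked to choose the enantioface at which the tethered diene terminus C5 attacks; the closest known reaction types are the acid-promoted formal [3+2] addition of tertiary benzylic cations to alkenes that gives indanes (as in the cyclodimerisation of alpha-methylstyrene), its intramolecular use in arene-terminated cation–olefin bicyclisations under Bi(OTf)3 or SnCl4, and imidodiphosphorimidate-catalysed enantioselective cation–olefin cyclisations. Ring A closes by 6-exo-trig attack of C5 on C10 through a chair in which the aryl group and the dienyl unit are both equatorial and the C10 methyl is axial, which sets the trans C5/C10 relationship (an axial aryl group would meet the axial C4 methyl), and the gem-dimethyl group speeds the closure. The allyl cation 17 so formed is captured at C7 by arene carbon C8, the only free ortho position and one that is para to the 12-OMe and ortho to the 14-OMe group, in a Friedel–Crafts closure of the five-membered ring B (indane mode); the seven-membered alternative through the far allyl terminus is excluded by the E geometry of the cation. C7 is set by the rotamer of 17 that keeps the vinyl group away from the gem-dimethyl carbon, which is also the thermodynamically preferred arrangement once vinyl has become formyl. The step needs enantioface control at C10 (catalyst), trans diastereocontrol (chair) and C-alkylation at C8 in preference to proton loss, which the high nucleophilicity of that position should secure.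

Step 8
Reactants: 18 (4bS,8aS,9R)-9-ethenyl-1,3,4-trimethoxy-4b,8,8-trimethyl-2-(propan-2-yl)-4b,5,6,7,8,8a-hexahydro-9H-fluorene
Product: 20 (4bS,8aS,9R)-1,3,4-trimethoxy-4b,8,8-trimethyl-2-(propan-2-yl)-4b,5,6,7,8,8a-hexahydro-9H-fluorene-9-carbaldehyde, via vicinal diol 19 (not isolated)
Conditions: OsO4 (2 mol %), NaIO4 (4 equiv), 2,6-lutidine (2 equiv), 1,4-dioxane/H2O 3:1, rt
Reagents that add atoms: sodium periodate, [Na+].[O-]I(=O)(=O)=O; osmium tetroxide, O=[Os](=O)(=O)=O (catalytic oxygen relay)
Why: Lemieux–Johnson cleavage (dihydroxylation, then periodate scission) of the only alkene leaves the electron-rich arene untouched, and C7 keeps its configuration, formyl trans to the gem-dimethyl carbon being also the thermodynamic arrangement should any epimerisation occur.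

Step 9
Reactants: 20 (4bS,8aS,9R)-1,3,4-trimethoxy-4b,8,8-trimethyl-2-(propan-2-yl)-4b,5,6,7,8,8a-hexahydro-9H-fluorene-9-carbaldehyde
Product: 21 (4bS,8aS,9R)-3-methoxy-4b,8,8-trimethyl-1,4-dioxo-2-(propan-2-yl)-4,4b,5,6,7,8,8a,9-octahydro-1H-fluorene-9-carbaldehyde
Conditions: (NH4)2Ce(NO3)6 (2.5 equiv), MeCN/H2O 3:1, 0 °C, 15 min; used at once
Reagents that add atoms: water, O
Why: Oxidative demethylation of the para-dimethoxyarene pair (C11/C14) by tetravalent cerium should give the para-quinone and leave the 12-OMe group as a vinylogous ester; the short, cold, acidic conditions should spare the formyl group and the stereocentres.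

Step 10
Reactants: 21 (4bS,8aS,9R)-3-methoxy-4b,8,8-trimethyl-1,4-dioxo-2-(propan-2-yl)-4,4b,5,6,7,8,8a,9-octahydro-1H-fluorene-9-carbaldehyde; 22 myrcene (7-methyl-3-methylideneocta-1,6-diene)
Product: 23 12-O-methyl ether of the target (Diels–Alder adduct; C5 S, C7 R, C8 S, C9 R, C10 S)
Conditions: Eu(fod)3 (0.3 equiv; fod = 6,6,7,7,8,8,8-heptafluoro-2,2-dimethyloctane-3,5-dionate), 22 (8 equiv), toluene, 50 °C, dark, sealed tube
Reagents that add atoms: none
Why: Lewis acid-catalysed intermolecular Diels–Alder reaction of a quinone, in which Eu(fod)3 should bind the more basic and less hindered vinylogous-ester carbonyl C14=O so that C9 becomes the electrophilic terminus and takes the more nucleophilic CH2 of myrcene (the one on the substituted diene carbon, "para" orientation), while suprafacial addition to the face of C8=C9 opposite the axial C10 methyl (the face of H-5 and of the pseudo-equatorial formyl group) sets the quaternary stereocentres C8 and C9 cis to each other and anti to that methyl.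

Step 11
Reactants: 23 12-O-methyl ether of the target
Product: 24 target, CNP0239256.1
Conditions: LiOH (3 equiv), THF/H2O 3:1, 0 °C → rt; 1 M HCl to pH 3
Reagents that add atoms: lithium hydroxide, [Li+].[OH-]
Why: Hydrolysis of the vinylogous methyl ester by conjugate addition–elimination of hydroxide at C12 gives the enolised trione; it is placed after the cycloaddition because 23 is no longer a quinone that base could tautomerise, and C7 already has its thermodynamic configuration, so no stereocentre should change.

**Compound list**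

1 | 1,2,4-trimethoxybenzene | COc1ccc(OC)c(OC)c1 | starting material
2 | (2,3,6-trimethoxyphenyl)lithium (not isolated) | [Li]c1c(OC)ccc(OC)c1OC | intermediate
3 | 2-(2,3,6-trimethoxyphenyl)propan-2-ol | COc1ccc(OC)c(C(C)(C)O)c1OC | intermediate
4 | 1,2,4-trimethoxy-3-(propan-2-yl)benzene | COc1ccc(OC)c(C(C)C)c1OC | intermediate
5 | 2-methylpropanenitrile | CC(C)C#N | starting material
6 | 2-(3-chloropropyl)-2-methyl-1,3-dioxolane | CC1(CCCCl)OCCO1 | starting material
7 | 2-lithio-2-methylpropanenitrile (not isolated) | [Li]C(C)(C)C#N | intermediate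
8 | 2,2-dimethyl-5-(2-methyl-1,3-dioxolan-2-yl)pentanenitrile | CC1(CCCC(C)(C)C#N)OCCO1 | intermediate
9 | N-(diisobutylalumanyl)-2,2-dimethyl-5-(2-methyl-1,3-dioxolan-2-yl)pentan-1-imine (not isolated) | CC(C)C[Al](CC(C)C)N=CC(C)(C)CCCC1(C)OCCO1 | intermediate
10 | 2,2-dimethyl-5-(2-methyl-1,3-dioxolan-2-yl)pentanal | CC1(CCCC(C)(C)C=O)OCCO1 | intermediate
11 | 2-[(5E)-4,4-dimethylocta-5,7-dien-1-yl]-2-methyl-1,3-dioxolane (not isolated) | CC1(CCCC(C)(C)/C=C/C=C)OCCO1 | intermediate
12 | (7E)-6,6-dimethyldeca-7,9-dien-2-one | CC(=O)CCCC(C)(C)/C=C/C=C | intermediate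
13 | [2,3,5-trimethoxy-4-(propan-2-yl)phenyl]lithium (not isolated) | [Li]c1cc(OC)c(C(C)C)c(OC)c1OC | intermediate
14 | dichloro[2,3,5-trimethoxy-4-(propan-2-yl)phenyl]cerium (not isolated) | Cl[Ce](Cl)c1cc(OC)c(C(C)C)c(OC)c1OC | intermediate
15 | (7E)-6,6-dimethyl-2-[2,3,5-trimethoxy-4-(propan-2-yl)phenyl]deca-7,9-dien-2-ol (racemic) | COc1cc(C(C)(O)CCCC(C)(C)/C=C/C=C)c(OC)c(OC)c1C(C)C | intermediate
16 | (7E)-6,6-dimethyl-2-[2,3,5-trimethoxy-4-(propan-2-yl)phenyl]deca-7,9-dien-2-ylium (not isolated) | COc1cc([C+](C)CCCC(C)(C)/C=C/C=C)c(OC)c(OC)c1C(C)C | intermediate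
17 | 1-{(1S,2S)-2,6,6-trimethyl-2-[2,3,5-trimethoxy-4-(propan-2-yl)phenyl]cyclohexyl}prop-2-en-1-ylium (not isolated) | COc1cc([C@@]2(C)CCCC(C)(C)[C@@H]2[CH+]C=C)c(OC)c(OC)c1C(C)C | intermediate
18 | (4bS,8aS,9R)-9-ethenyl-1,3,4-trimethoxy-4b,8,8-trimethyl-2-(propan-2-yl)-4b,5,6,7,8,8a-hexahydro-9H-fluorene | COc1c(C(C)C)c(OC)c(OC)c2c1[C@H](C=C)[C@H]1C(C)(C)CCC[C@]21C | intermediate
19 | 1-[(4bS,8aS,9R)-1,3,4-trimethoxy-4b,8,8-trimethyl-2-(propan-2-yl)-4b,5,6,7,8,8a-hexahydro-9H-fluoren-9-yl]ethane-1,2-diol (carbinol epimers, not isolated) | COc1c(C(C)C)c(OC)c(OC)c2c1[C@H](C(O)CO)[C@H]1C(C)(C)CCC[C@]21C | intermediate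
20 | (4bS,8aS,9R)-1,3,4-trimethoxy-4b,8,8-trimethyl-2-(propan-2-yl)-4b,5,6,7,8,8a-hexahydro-9H-fluorene-9-carbaldehyde | COc1c(C(C)C)c(OC)c(OC)c2c1[C@H](C=O)[C@H]1C(C)(C)CCC[C@]21C | intermediate
21 | (4bS,8aS,9R)-3-methoxy-4b,8,8-trimethyl-1,4-dioxo-2-(propan-2-yl)-4,4b,5,6,7,8,8a,9-octahydro-1H-fluorene-9-carbaldehyde | CC(C)C1=C(OC)C(=O)C2=C(C1=O)[C@H](C=O)[C@H]1C(C)(C)CCC[C@]21C | intermediate
22 | myrcene (7-methyl-3-methylideneocta-1,6-diene) | CC(C)=CCCC(=C)C=C | starting material
23 | 12-O-methyl ether of the target: myrcene adduct across C8=C9 of 21, ring D on the face opposite the C10 methyl, 4-methylpent-3-enyl carbon joined through CH2 to C9 (C5 S, C7 R, C8 S, C9 R, C10 S) | CC(C)=CCCC1=CC[C@@]23C(=O)C(C(C)C)=C(OC)C(=O)[C@]2(C1)[C@@]1(C)CCCC(C)(C)[C@@H]1[C@H]3C=O | intermediate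
24 | CNP0239256.1: the 12-hydroxy-11,14-dione with rings A–D as defined above (C5 S, C7 R, C8 S, C9 R, C10 S) | CC(C)=CCCC1=CC[C@@]23C(=O)C(C(C)C)=C(O)C(=O)[C@]2(C1)[C@@]1(C)CCCC(C)(C)[C@@H]1[C@H]3C=O | target

**Step count and risks**

Total step count: 11. Longest linear sequence: 9 steps (steps 3–11, from 2-methylpropanenitrile).

Steps most likely to fail:

1. Step 7 (proposed new method). The highly stabilised benzylic cation may pair too loosely with the chiral anion, so enantioface control is lost. Elimination to styrenes or erosion of the trans ring fusion may also compete. Fallback with known chemistry, setting out from 15: the achiral Lewis acid Bi(OTf)3 (5 mol %, CH2Cl2, 0 °C) should bring about the same cationic bicyclisation without chiral information. This would give 18 together with its mirror image (4bR,8aR,9S)-9-ethenyl-1,3,4-trimethoxy-4b,8,8-trimethyl-2-(propan-2-yl)-4b,5,6,7,8,8a-hexahydro-9H-fluorene F1. The two are separated by preparative chromatography on a chiral stationary phase (amylose tris(3,5-dimethylphenylcarbamate)), and the route is rejoined at 18.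

2. Step 10. Cycloaddition at the tetrasubstituted C8=C9 bond may be so slow that other processes take over: Lewis-acid-induced ene or Prins reaction of the formyl group with myrcene, tautomerisation of the formyl quinone to an aromatic hydroquinone enal, or erosion of regiocontrol by the weakly directing alkyl group. Fallback, setting out from 21: the small, far more nucleophilic and more strongly directing 2-(trimethylsilyloxy)buta-1,3-diene (Eu(fod)3, CH2Cl2, rt) should add with the same orientation and facial sense to give the ring D trimethylsilyl enol ether F2 (silyloxy carbon joined through CH2 to C9). Treatment with N-phenylbis(trifluoromethanesulfonimide) and CsF (1,2-dimethoxyethane, rt) should convert it regiospecifically into the ring D enol triflate F3. Negishi coupling of F3 with (4-methylpent-3-en-1-yl)zinc bromide (from 5-bromo-2-methylpent-2-ene and zinc; Pd(dppf)Cl2, THF, rt) installs the side chain, and the route is rejoined at 23.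

3. Step 6. Lithiation may occur at the other ring position (ortho to the 4-OMe group), or the ketone may be enolised instead of attacked. Fallback, setting out from 4: electrophilic bromination (N-bromosuccinimide, MeCN, 0 °C) blocks the position para to the 2-OMe group and gives 1-bromo-2,4,5-trimethoxy-3-(propan-2-yl)benzene F4, which has a single ring proton, flanked by Br and OMe. Deprotonation there (LiN(i-Pr)2, THF, −78 °C), transmetalation with CeCl3 and addition to 12 should give (7E)-2-[2-bromo-3,5,6-trimethoxy-4-(propan-2-yl)phenyl]-6,6-dimethyldeca-7,9-dien-2-ol F5. Bromine–lithium exchange (n-BuLi, 2.2 equiv, THF, −78 °C) and a methanol quench remove the halogen, and the route is rejoined at 15.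

Further compounds
F1 | step 7 | (4bR,8aR,9S)-9-ethenyl-1,3,4-trimethoxy-4b,8,8-trimethyl-2-(propan-2-yl)-4b,5,6,7,8,8a-hexahydro-9H-fluorene | COc1c(C(C)C)c(OC)c(OC)c2c1[C@@H](C=C)[C@@H]1C(C)(C)CCC[C@@]21C
F2 | step 10 | ring D trimethylsilyl enol ether (23 with OSiMe3 in place of the 4-methylpent-3-enyl group) | C[Si](C)(C)OC1=CC[C@@]23C(=O)C(C(C)C)=C(OC)C(=O)[C@]2(C1)[C@@]1(C)CCCC(C)(C)[C@@H]1[C@H]3C=O
F3 | step 10 | ring D enol triflate (23 with OSO2CF3 in place of the 4-methylpent-3-enyl group) | O=S(=O)(OC1=CC[C@@]23C(=O)C(C(C)C)=C(OC)C(=O)[C@]2(C1)[C@@]1(C)CCCC(C)(C)[C@@H]1[C@H]3C=O)C(F)(F)F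
F4 | step 6 | 1-bromo-2,4,5-trimethoxy-3-(propan-2-yl)benzene | COc1cc(Br)c(OC)c(C(C)C)c1OC
F5 | step 6 | (7E)-2-[2-bromo-3,5,6-trimethoxy-4-(propan-2-yl)phenyl]-6,6-dimethyldeca-7,9-dien-2-ol | COc1c(C(C)(O)CCCC(C)(C)/C=C/C=C)c(Br)c(OC)c(C(C)C)c1OC
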